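**Retrosynthetic overview**
1. Target 21 is the monoacetate of the C2-symmetric 2,5-dihydroxy-3,6-diaryl-1,4-benzoquinone 19. One of its two equivalent quinone hydroxyls is acetylated and the two aryl tert-butyl ethers are then removed with acid. 19 comes from hydroquinone 17 by Ag2O oxidation and hydrolysis of two vinylogous methyl esters.
2. Feature: the fully substituted six-membered ring (carbonyl carbons C1/C4, oxygen-bearing C2/C5, aryl-bearing C3/C6) is a cyclobutenone C1(=O)–C2(OMe)=C3(Ar)–C4(OH) that carries the enol-ether alkene C5(OMe)=C6H(Ar) on C4; only the C6–C1 bond is absent.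
3. Key disconnection C6–C1: thermal opening of cyclobutenone 14 to a dienylketene and 6π closure. This is the only ring formed in the route; the four-membered ring is bought as dimethyl squarate.
4. 14 is built on dimethyl squarate by two ordered 1,2-additions (α-lithiated Z-enol ether first, aryllithium second), with O-silylation between them and a TFAA-triggered carbonyl transposition after them.
5. The phenols are carried as tert-butyl ethers: unlike benzyl ethers they have no C–H that s-BuLi removes, they resist NaOH, and they leave under acid without reducing the quinone.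

Key step: step 5

Assumption: the target has no stereocentre; 8, 13, 14 and 16 are racemic, 11 and 12 are diastereomer mixtures, and the Z descriptors refer only to the enol-ether alkene.

**Step 1**
Reactants: 1 4-tert-butoxybenzaldehyde; 2 (methoxymethyl)triphenylphosphonium chloride
Product: 4 1-tert-butoxy-4-[(Z)-2-methoxyethenyl]benzene, via phosphorus ylide 3 (not isolated)
Conditions: KN(SiMe3)2, THF, 0 °C; then 1, −78 °C → rt; chromatography on Et3N-deactivated SiO2, Z isomer collected
Reagents that add atoms: none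
Why: Wittig olefination with the non-stabilised α-methoxy ylide under salt-free conditions should give the enol ether as a mixture of geometric isomers, from which the Z isomer (α-hydrogen cis to the β-hydrogen, hence the one that should lithiate cleanly in step 2) is separated while the E isomer is set aside.

**Step 2**
Reactants: 4 1-tert-butoxy-4-[(Z)-2-methoxyethenyl]benzene; 5 dimethyl squarate
Product: 8 4-[(Z)-2-(4-tert-butoxyphenyl)-1-methoxyethenyl]-2,3-dimethoxy-4-(trimethylsilyloxy)cyclobut-2-en-1-one (racemic), via vinyllithium 6 (not isolated), via lithium alkoxide 7 (not isolated)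
Conditions: s-BuLi, THF, −78 → −50 °C; cannulate into 5 (1.2 equiv), THF, −78 °C; TMSCl, −78 → −20 °C
Reagents that add atoms: chlorotrimethylsilane, C[Si](C)(C)Cl
Why: Oxygen-assisted vinylic α-deprotonation of the Z-enol ether (alkene geometry retained) is followed by 1,2-addition of the vinyllithium to one squarate carbonyl and O-silylation of the tertiary alkoxide; inverse addition to excess 5 at −78 °C limits double addition, and the carbinol centre forms racemic.

**Step 3**
Reactants: 8 4-[(Z)-2-(4-tert-butoxyphenyl)-1-methoxyethenyl]-2,3-dimethoxy-4-(trimethylsilyloxy)cyclobut-2-en-1-one; 9 1-bromo-4-tert-butoxybenzene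
Product: 13 3-(4-tert-butoxyphenyl)-4-[(Z)-2-(4-tert-butoxyphenyl)-1-methoxyethenyl]-2-methoxy-4-(trimethylsilyloxy)cyclobut-2-en-1-one (racemic), via aryllithium 10 (not isolated), via diol monoalkoxide 11 (not isolated), via allylic trifluoroacetate 12 (not isolated)
Conditions: 9, n-BuLi, THF, −78 °C; add 8, −78 °C; TFAA, −78 °C; sat. aq. NaHCO3, → rt
Reagents that add atoms: water, O
Why: Bromine–lithium exchange gives the aryllithium, which adds 1,2 to the remaining vinylogous-ester carbonyl; trifluoroacetylation of the new alkoxide then triggers methoxy-assisted ionisation and hydrolysis of the methoxy-oxocarbenium on basic work-up (1,3-carbonyl transposition), which puts the aryl on the ring alkene next to the silyloxy carbon while the silyl ether keeps the other carbinol from ionising and the enol ether never meets aqueous acid.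

**Step 4**
Reactants: 13 3-(4-tert-butoxyphenyl)-4-[(Z)-2-(4-tert-butoxyphenyl)-1-methoxyethenyl]-2-methoxy-4-(trimethylsilyloxy)cyclobut-2-en-1-one
Product: 14 3-(4-tert-butoxyphenyl)-4-[(Z)-2-(4-tert-butoxyphenyl)-1-methoxyethenyl]-4-hydroxy-2-methoxycyclobut-2-en-1-one (racemic)
Conditions: TBAF, AcOH (1:1), THF, 0 °C
Reagents that add atoms: none
Why: Fluoride-mediated desilylation of the tertiary trimethylsilyl ether, buffered with acetic acid so that neither the base-sensitive 4-hydroxycyclobutenone nor the acid-sensitive enol ether is exposed to extremes of pH.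

**Step 5**
Reactants: 14 3-(4-tert-butoxyphenyl)-4-[(Z)-2-(4-tert-butoxyphenyl)-1-methoxyethenyl]-4-hydroxy-2-methoxycyclobut-2-en-1-one
Product: 17 2,5-bis(4-tert-butoxyphenyl)-3,6-dimethoxybenzene-1,4-diol, via dienylketene 15 (not isolated), via cyclohexadienone 16 (not isolated)
Conditions: toluene (0.02 M, degassed), 110 °C, Ar
Reagents that add atoms: none
Why: Moore rearrangement: thermal conrotatory 4π opening breaks the C1–C4 bond of the cyclobutenone and gives dienylketene 15, whose ketene carbon and styryl CH are the termini of a hexatriene; a disrotatory 6π electrocyclisation joins them and closes the six-membered carbocycle as cyclohexadienone 16, which enolises to the aromatic hydroquinone 17. The closest known reaction type is the thermolysis of 4-alkenyl-4-hydroxycyclobutenones to hydroquinones, a well-precedented process. The ring is closed in the 6π-electrocyclic mode with one new C–C bond, and no stereocentre results because the carbinol carbon of 14 becomes sp2 and the sp3 carbon of 16 is lost on tautomerisation. The selectivity needed is torquoselectivity in the ring opening: the C4 hydroxyl, the stronger donor, should rotate outward and so turn the alkenyl group inward, cis to the ketene, so that cyclisation outruns capture of the ketene by the hydroxyl. The Z-alkene of 14 leaves only hydrogen on the inside of the closing terminus, and the substituent sequence O, OMe, Ar, O, OMe, Ar is already fixed by the order of additions in steps 2 and 3, so no regiochemical choice arises.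

**Step 6**
Reactants: 17 2,5-bis(4-tert-butoxyphenyl)-3,6-dimethoxybenzene-1,4-diol
Product: 18 2,5-bis(4-tert-butoxyphenyl)-3,6-dimethoxycyclohexa-2,5-diene-1,4-dione
Conditions: Ag2O, Na2SO4, CH2Cl2, rt
Reagents that add atoms: none
Why: Two-electron oxidation of the electron-rich para-hydroquinone to the quinone by Ag2O under neutral conditions that leave the aryl tert-butyl ethers and methoxy groups untouched.

**Step 7**
Reactants: 18 2,5-bis(4-tert-butoxyphenyl)-3,6-dimethoxycyclohexa-2,5-diene-1,4-dione
Product: 19 2,5-bis(4-tert-butoxyphenyl)-3,6-dihydroxycyclohexa-2,5-diene-1,4-dione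
Conditions: NaOH (2 M aq), MeOH/THF, 50 °C; then 1 M HCl, 0 °C
Reagents that add atoms: sodium hydroxide, [Na+].[OH-]
Why: Addition–elimination of hydroxide at the two methoxy-bearing quinone carbons (saponification of vinylogous esters) gives the bis-enolate, which is protonated on cold acidic work-up; aryl tert-butyl ethers are inert to aqueous base and to brief cold dilute acid.

**Step 8**
Reactants: 19 2,5-bis(4-tert-butoxyphenyl)-3,6-dihydroxycyclohexa-2,5-diene-1,4-dione
Product: 20 2,5-bis(4-tert-butoxyphenyl)-4-hydroxy-3,6-dioxocyclohexa-1,4-dien-1-yl acetate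
Conditions: Et3N (2.2 equiv), Ac2O (1.0 equiv), CH2Cl2, −20 °C; cold 0.5 M HCl work-up; chromatography
Reagents that add atoms: acetic anhydride, CC(=O)OC(C)=O
Why: O-acylation of the dianion of the symmetric dihydroxyquinone with one equivalent of anhydride: the two hydroxyls are equivalent and the dianion is a better nucleophile than the monoacetate mono-anion that forms, so the monoacetate should predominate and is separated from residual 19 and any diacetate.

**Step 9**
Reactants: 20 2,5-bis(4-tert-butoxyphenyl)-4-hydroxy-3,6-dioxocyclohexa-1,4-dien-1-yl acetate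
Product: 21 4-hydroxy-2,5-bis(4-hydroxyphenyl)-3,6-dioxocyclohexa-1,4-dien-1-yl acetate
Conditions: TFA/CH2Cl2 (1:1), 0 °C → rt, N2 sparge
Reagents that add atoms: none
Why: Acid-mediated cleavage of both aryl tert-butyl ethers (E1 loss of 2-methylpropene) under anhydrous, non-nucleophilic and non-reducing conditions that should leave the enol acetate and the quinone intact.

**Compound list**
1 | 4-tert-butoxybenzaldehyde | CC(C)(C)Oc1ccc(C=O)cc1 | starting material
2 | (methoxymethyl)triphenylphosphonium chloride | COC[P+](c1ccccc1)(c1ccccc1)c1ccccc1.[Cl-] | starting material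
3 | (methoxymethylidene)triphenylphosphorane | COC=P(c1ccccc1)(c1ccccc1)c1ccccc1 | intermediate
4 | 1-tert-butoxy-4-[(Z)-2-methoxyethenyl]benzene | CO/C=C\c1ccc(OC(C)(C)C)cc1 | intermediate
5 | dimethyl squarate (3,4-dimethoxycyclobut-3-ene-1,2-dione) | COC1=C(OC)C(=O)C1=O | starting material
6 | [(Z)-2-(4-tert-butoxyphenyl)-1-methoxyethenyl]lithium | [Li]/C(OC)=C/c1ccc(OC(C)(C)C)cc1 | intermediate
7 | lithium 1-[(Z)-2-(4-tert-butoxyphenyl)-1-methoxyethenyl]-2,3-dimethoxy-4-oxocyclobut-2-en-1-olate (racemic) | COC1=C(OC)C([O-])(/C(OC)=C/c2ccc(OC(C)(C)C)cc2)C1=O.[Li+] | intermediate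
8 | 4-[(Z)-2-(4-tert-butoxyphenyl)-1-methoxyethenyl]-2,3-dimethoxy-4-(trimethylsilyloxy)cyclobut-2-en-1-one (racemic) | COC1=C(OC)C(O[Si](C)(C)C)(/C(OC)=C/c2ccc(OC(C)(C)C)cc2)C1=O | intermediate
9 | 1-bromo-4-tert-butoxybenzene | CC(C)(C)Oc1ccc(Br)cc1 | starting material
10 | (4-tert-butoxyphenyl)lithium | [Li]c1ccc(OC(C)(C)C)cc1 | intermediate
11 | lithium 1-(4-tert-butoxyphenyl)-4-[(Z)-2-(4-tert-butoxyphenyl)-1-methoxyethenyl]-2,3-dimethoxy-4-(trimethylsilyloxy)cyclobut-2-en-1-olate (diastereomer mixture) | COC1=C(OC)C(O[Si](C)(C)C)(/C(OC)=C/c2ccc(OC(C)(C)C)cc2)C1([O-])c3ccc(OC(C)(C)C)cc3.[Li+] | intermediate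
12 | 1-(4-tert-butoxyphenyl)-4-[(Z)-2-(4-tert-butoxyphenyl)-1-methoxyethenyl]-2,3-dimethoxy-4-(trimethylsilyloxy)cyclobut-2-en-1-yl trifluoroacetate (diastereomer mixture) | COC1=C(OC)C(O[Si](C)(C)C)(/C(OC)=C/c2ccc(OC(C)(C)C)cc2)C1(OC(=O)C(F)(F)F)c3ccc(OC(C)(C)C)cc3 | intermediate
13 | 3-(4-tert-butoxyphenyl)-4-[(Z)-2-(4-tert-butoxyphenyl)-1-methoxyethenyl]-2-methoxy-4-(trimethylsilyloxy)cyclobut-2-en-1-one (racemic) | COC1=C(c2ccc(OC(C)(C)C)cc2)C(O[Si](C)(C)C)(/C(OC)=C/c2ccc(OC(C)(C)C)cc2)C1=O | intermediate
14 | 3-(4-tert-butoxyphenyl)-4-[(Z)-2-(4-tert-butoxyphenyl)-1-methoxyethenyl]-4-hydroxy-2-methoxycyclobut-2-en-1-one (racemic) | COC1=C(c2ccc(OC(C)(C)C)cc2)C(O)(/C(OC)=C/c2ccc(OC(C)(C)C)cc2)C1=O | intermediate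
15 | (3E,5Z)-3,6-bis(4-tert-butoxyphenyl)-4-hydroxy-2,5-dimethoxyhexa-1,3,5-trien-1-one | COC(=C=O)/C(c1ccc(OC(C)(C)C)cc1)=C(O)\C(OC)=C\c1ccc(OC(C)(C)C)cc1 | intermediate
16 | 3,6-bis(4-tert-butoxyphenyl)-4-hydroxy-2,5-dimethoxycyclohexa-2,4-dien-1-one (racemic) | COC1=C(c2ccc(OC(C)(C)C)cc2)C(O)=C(OC)C(c2ccc(OC(C)(C)C)cc2)C1=O | intermediate
17 | 2,5-bis(4-tert-butoxyphenyl)-3,6-dimethoxybenzene-1,4-diol | COc1c(O)c(-c2ccc(OC(C)(C)C)cc2)c(OC)c(O)c1-c1ccc(OC(C)(C)C)cc1 | intermediate
18 | 2,5-bis(4-tert-butoxyphenyl)-3,6-dimethoxycyclohexa-2,5-diene-1,4-dione | COC1=C(c2ccc(OC(C)(C)C)cc2)C(=O)C(OC)=C(c2ccc(OC(C)(C)C)cc2)C1=O | intermediate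
19 | 2,5-bis(4-tert-butoxyphenyl)-3,6-dihydroxycyclohexa-2,5-diene-1,4-dione | OC1=C(c2ccc(OC(C)(C)C)cc2)C(=O)C(O)=C(c2ccc(OC(C)(C)C)cc2)C1=O | intermediate
20 | 2,5-bis(4-tert-butoxyphenyl)-4-hydroxy-3,6-dioxocyclohexa-1,4-dien-1-yl acetate | CC(=O)OC1=C(c2ccc(OC(C)(C)C)cc2)C(=O)C(O)=C(c2ccc(OC(C)(C)C)cc2)C1=O | intermediate
21 | 4-hydroxy-2,5-bis(4-hydroxyphenyl)-3,6-dioxocyclohexa-1,4-dien-1-yl acetate | CC(=O)OC1=C(c2ccc(O)cc2)C(=O)C(O)=C(c2ccc(O)cc2)C1=O | target

**Step count**
Total steps: 9. Longest linear sequence: 9 steps (1 → 4 → 8 → 13 → 14 → 17 → 18 → 19 → 20 → 21); 9 enters in step 3 without separate steps.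

**Steps most likely to fail**

Step 5 (ring expansion). What may go wrong: the ring opening is reversible, and if the hydroxyl rotates inward the ketene is captured by it (lactonisation to a furanone) instead of closing onto the styryl carbon; the electron-rich enol ether and the air-sensitive hydroquinone may also degrade at 110 °C. Fallback, setting out from 9 and returning at 18: the ring is not built but bought. Aryllithium 10 (from 9, n-BuLi, THF, −78 °C) is quenched with B(OMe)3 and aqueous acid to give (4-tert-butoxyphenyl)boronic acid F1. Tetrabromo-1,4-benzoquinone with NaOMe in MeOH gives 2,5-dibromo-3,6-dimethoxycyclohexa-2,5-diene-1,4-dione F2 by twofold addition–elimination. A twofold Suzuki–Miyaura coupling of F2 with F1 (Pd(PPh3)4, K2CO3, dioxane/H2O, 90 °C) gives 18, and the route resumes at step 7.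

Step 2 (α-lithiation and mono-addition). What may go wrong: the alkyllithium may add across the styryl double bond or metalate the arene instead of removing the vinylic α-hydrogen; the α-alkoxyvinyllithium may lose LiOMe to the arylalkyne on warming; a second equivalent may add to the squarate. Fallback, setting out from 4 (either geometric isomer serves), 9 and 5 and returning at 17: the vinyl anion is made by halogen–lithium exchange and the two squarate additions are swapped.
- Bromine adds to 4 (CH2Cl2, −78 °C) to give 1-tert-butoxy-4-(1,2-dibromo-2-methoxyethyl)benzene F3, which loses HBr with Et3N in the same flask to give 1-[(Z)-1-bromo-2-methoxyethenyl]-4-tert-butoxybenzene F4 (the α-bromo ether ionises and the benzylic hydrogen leaves).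
- Aryllithium 10 adds to 5 (THF, −78 °C) to give lithium 1-(4-tert-butoxyphenyl)-2,3-dimethoxy-4-oxocyclobut-2-en-1-olate F5; TFAA and then aqueous NaHCO3 convert it into 3-(4-tert-butoxyphenyl)-4-methoxycyclobut-3-ene-1,2-dione F6.
- Bromine–lithium exchange on F4 (n-BuLi, THF, −78 °C) gives [(E)-1-(4-tert-butoxyphenyl)-2-methoxyethenyl]lithium F7, whose lithium is cis to the methoxy group and so cannot lose LiOMe by anti elimination.
- F7 adds to the more electrophilic carbonyl of F6 (the one next to the methoxy-bearing carbon) to give 2-(4-tert-butoxyphenyl)-4-[(Z)-1-(4-tert-butoxyphenyl)-2-methoxyethenyl]-4-hydroxy-3-methoxycyclobut-2-en-1-one F8.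
- Heating F8 in toluene at 110 °C (the same ring opening and 6π closure, now joining the ketene carbon to the methoxy-bearing alkene carbon) gives hydroquinone 17, because the sequence O, aryl, OMe, O, aryl, OMe around the ring is the same. The route resumes at step 6.

Step 8 (monoacetylation). What may go wrong: acetyl transfer between quinone oxygens and over-acylation may level the mixture toward unreacted diol, monoacetate and diacetate, and the vinylogous anhydride may hydrolyse on work-up. Fallback, setting out from 19 and returning at 20: the desymmetrisation is done by removal instead of addition. Exhaustive acetylation of 19 (Ac2O, pyridine, DMAP, rt) gives 2,5-bis(4-tert-butoxyphenyl)-3,6-dioxocyclohexa-1,4-diene-1,4-diyl diacetate F9. Methanolysis with one equivalent of NaHCO3 in MeOH/THF at 0 °C should stop after the first acetate, since the hydroxyquinone anion that forms makes the second acetate a poorer acyl donor. Cold acidic work-up gives 20.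

**Further compounds**
F1 | step 5 | (4-tert-butoxyphenyl)boronic acid | CC(C)(C)Oc1ccc(B(O)O)cc1
F2 | step 5 | 2,5-dibromo-3,6-dimethoxycyclohexa-2,5-diene-1,4-dione | COC1=C(Br)C(=O)C(OC)=C(Br)C1=O
F3 | step 2 | 1-tert-butoxy-4-(1,2-dibromo-2-methoxyethyl)benzene (diastereomer mixture) | COC(Br)C(Br)c1ccc(OC(C)(C)C)cc1
F4 | step 2 | 1-[(Z)-1-bromo-2-methoxyethenyl]-4-tert-butoxybenzene | CO/C=C(\Br)c1ccc(OC(C)(C)C)cc1
F5 | step 2 | lithium 1-(4-tert-butoxyphenyl)-2,3-dimethoxy-4-oxocyclobut-2-en-1-olate (racemic) | COC1=C(OC)C([O-])(c2ccc(OC(C)(C)C)cc2)C1=O.[Li+]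
F6 | step 2 | 3-(4-tert-butoxyphenyl)-4-methoxycyclobut-3-ene-1,2-dione | COC1=C(c2ccc(OC(C)(C)C)cc2)C(=O)C1=O
F7 | step 2 | [(E)-1-(4-tert-butoxyphenyl)-2-methoxyethenyl]lithium | CO/C=C(\[Li])c1ccc(OC(C)(C)C)cc1
F8 | step 2 | 2-(4-tert-butoxyphenyl)-4-[(Z)-1-(4-tert-butoxyphenyl)-2-methoxyethenyl]-4-hydroxy-3-methoxycyclobut-2-en-1-one (racemic) | CO/C=C(\C1(O)C(OC)=C(c2ccc(OC(C)(C)C)cc2)C1=O)c3ccc(OC(C)(C)C)cc3
F9 | step 8 | 2,5-bis(4-tert-butoxyphenyl)-3,6-dioxocyclohexa-1,4-diene-1,4-diyl diacetate | CC(=O)OC1=C(c2ccc(OC(C)(C)C)cc2)C(=O)C(OC(C)=O)=C(c2ccc(OC(C)(C)C)cc2)C1=O
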